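## Structural features

The target is a 1-aryl-1,2-dihydronaphthalene lignan. Ring A is a benzene ring with methoxy groups at C6 and C8 and a free hydroxyl at C7; it is fused to ring B, whose carbons are C1 (bearing the 4-hydroxy-3,5-dimethoxyphenyl group Ar′), C2 (bearing the hydroxymethyl carbon C9), C3 (bearing the methyl ester) and C4, with C3=C4 conjugated to ring A. The two stereocentres are neighbours: C1 (S), a doubly benzylic methine next to the C8 methoxy group, and C2 (R), with Ar′ and C9 trans. Three features are fragile. C2–H is allylic and γ to the enoate, so base can move the double bond to C2=C3 or lead on to the naphthalene. The C9 hydroxyl sits next to the C3 ester and can lactonise, above all while C3 is tetrahedral and cis. Both phenols are easily oxidised 2,6-dimethoxyphenols, the ring A one para to C4a and the Ar′ one para to C1. The real difficulty is to set C1 in the absolute sense on a crowded diarylmethine, relay it to C2, and introduce the C3=C4 enoate last without disturbing either centre. The key step exploits the C2–C3 bond: it joins a carboxyl-bearing carbon (C3) to a carbon (C2) whose substituent C9 can be the inner carbon of a vinyl group, the pattern left by an ester-enolate Claisen shift. Because ring A already links C4 (through C4a) to C1 (through C8a), the matching allyl ester is a ten-membered lactone. The C7 hydroxyl para to C4a additionally allows C3=C4 to be made through a ring A quinone methide.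

## Logic of the disconnections

**32 to 31.** The aryl O–Si bond on Ar′ and the alkyl O–Si bond at C9 are cut together. Both silyl groups leave under buffered fluoride, so the last step needs neither acid nor strong base. The demand is that the fluoride be buffered, so that the enoate and C2–H of 31 never meet alkoxide.

**31 to 29 to 28.** The C3=C4 π bond is removed (hydrogen added back at C3 and C4) and, one stage earlier, the ring A O–CH2Ph bond is restored. The C7 hydroxyl is para to C4a, so two-electron oxidation gives 30, and loss of C3–H rearomatises into C3=C4. The gain is that C3 becomes a tetrahedral carboxyl carbon whose configuration no longer matters, which opens the sigmatropic disconnection. The demand is that only the ring A oxygen be free at that point. The protecting groups are chosen for this: benzyl on ring A (removed by hydrogenolysis once no alkene is left), silyl on Ar′ and on C9. This avoids a selective cleavage of one silyl ether beside another and avoids an acid-labile acetal whose removal would expose the finished hydroxy enoate to acid.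

**28 to 27 to 25 to 24.** The C9–O bond is traced back to a C9=CH2 double bond, and the ester O–CH3 bond is cut. A vinyl group at C2 is exactly what a [3,3] shift leaves there. The demands are that periodate is used only while both phenols are covered, and that C9 never carries a free alkoxide cis to the C3 ester; 27 is therefore hydrosilylated directly to 28.

**24 to 21.** The C2–C3 bond is cut and the carboxyl oxygen is reconnected to the terminal vinyl carbon. Ring B and the C2 and C3 centres are exchanged for a ten-membered ring with one stereocentre (C1) and a Z alkene. The forward step must enolise at C3 and not at C1, and must pass through a boat-shaped array.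

**21 to 20.** The ring C=C bond is cut into two terminal alkenes. A ring that already holds the arene and the ester can only take a Z alkene, so geometry should follow from ring size. The demands are high dilution and no alkene migration towards C1.

**20 to 18 and 19; 18 to 16 to 15.** The ester C–O bond is cut, then the arm carbon is taken back to the alcohol level and its O–Si bond restored. A propanoate ortho to an aryl–metal bond would close to an indanone, so the arm passes through the arylation as a silyl ether. The demands are cleavage of the alkyl silyl ether beside the aryl one and an oxidation that spares the alkene and C1–H.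

**15 to 6 and 13.** The C1–C8a bond is cut. An SN2′ arylation of a cinnamyl chloride makes the diaryl methine and the vinyl group at once and is the only centre set under reagent control. The gain is two achiral aromatic pieces of similar size. The demand is γ-selectivity and enantioselectivity with a di-ortho-substituted arylmagnesium reagent.

**13 to 11 to 10 to 8 and 9; 8 to 7.** The C–Cl bond, the ester oxidation level, the Cα=Cβ bond and the aryl O–Si bond are cut in turn, back to 7 and 9. Each forward step is routine; the only demand is that 13, an electron-rich allylic chloride, is used without storage.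

**6 to 5 to 4 to 2 to 1.** The alkyl O–Si bond, the C–Br bond, the primary C–O bond (back to the terminal alkene) and the O–CH2Ph bond are cut in turn, back to 1. The two free ring positions of 4 are equivalent, so bromination needs only stoichiometric control.

## Other disconnections considered

**Alternative 1:** The cut is C1–C2. In the forward step, enamine activation of the C9 aldehyde of A1 by a diarylprolinol silyl ether lets C2 add 1,6 to the quinone methide carbon C1, closing ring B to A2; NaBH4 reduction and acetal removal would then give 32. In its favour, ring B, both stereocentres, the C3=C4 enoate and the free Ar′ phenol appear in one catalytic operation, nothing has to be erased afterwards, and the crowded C1–aryl environment is reached without an organometallic coupling. In step count and convergence it is clearly the better plan. Against it here, A1 combines an enolisable aldehyde with a quinone methide that lacks the bulky flanking groups on which enantioselective 1,6-additions usually rely, and the secondary amine can add to the methide itself. In A2 the C2–H is α to the aldehyde and γ to the enoate, so the same amine could epimerise C2, shift the double bond to C2=C3 or start aromatisation. On structure the two plans are equal: each closes ring B with one bond. On mechanism the alternative sets both centres under catalyst control in one event, which is equal or better if it holds; the chosen plan sets C1 by catalysis, derives C2 from it inside a ring, and creates the sensitive C2–H/enoate array only in the penultimate step under mild base. On step economy the alternative wins.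

**Alternative 2:** The cuts are C1–C2 and C3–C4, a [4+2] disconnection. Irradiation of the 2-benzylbenzaldehyde A3 with Ti(OiPr)4, a TADDOL-type diol and the (E)-enoate A4 would close ring B by photoenolisation and endo cycloaddition to give A5 with C1 to C4 set. Elimination of the C4 hydroxyl (cis to the ester, hence anti to C3–H) and deprotection would finish the route. In its favour, this is the most convergent plan: two simple fragments, two bonds, ring B and every stereocentre at once, a C4 oxygen ideally placed to become C3=C4, and no need to tell the two phenols apart. On convergence, protecting-group economy and step count it is better than the chosen plan. Against it here, A4 is an acyclic, weakly activated enoate without a second binding site, at the edge of what such titanium-templated photoenol additions accept. The dienol must also hold the large Ar′ group outward beside the C8 methoxy group, absolute control rests on a chelate normally needed in stoichiometric amount, and the para-activated benzylic alcohol of A5 ionises easily. On mechanism, regio-, endo/exo- and facial selectivity must all be won in one photochemical event, against a thermal shift whose selectivity rests on one existing centre.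

**Alternative 3:** The cut is C4–C4a. The aryl bromide A6, carrying the α-substituted acrylate, would cyclise with Pd(OAc)2, P(o-tol)3 and Et3N by 6-endo insertion at the terminal carbon C4 and β-hydride loss to give A7, the protected form of 32. In its favour, ring closure is the last skeletal event and delivers the C3=C4 enoate at the right oxidation level, so there is no C3 centre to erase, no quinone methide and no phenol differentiation. The end-game is shorter than in the chosen plan, which is a point for the alternative. Against it here, both stereocentres must first be built on an open chain, without a ring to relay C1 to C2. Insertion at the internal acrylate carbon (5-exo) competes with the 6-endo mode. β-Hydride loss towards C2, or re-addition of the metal hydride, would give the C2=C3 isomer or the naphthalene and so destroy C2. On structure the plans are equal (one ring, one bond). On mechanism the alternative's key step can erase a stereocentre, whereas the chosen key step creates one. On step economy the alternative is better after ring closure and probably equal before it.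

Key step: step 14

Remark on the chemistry: ring B is numbered C1 (Ar′-bearing) to C4, with C9 on C2 and ring A positions C5 to C8, in all names; ArSi stands for 4-[(tert-butyldimethylsilyl)oxy]-3,5-dimethoxyphenyl; the phosphoramidite enantiomer in step 9 is the one that delivers the S centre, to be fixed on a simple cinnamyl chloride.

## Route

Step 1
Reactants: 1 4-allyl-2,6-dimethoxyphenol
Product: 2 5-allyl-2-(benzyloxy)-1,3-dimethoxybenzene
Conditions: BnBr, K2CO3, DMF, 25 °C
Reagents that add atoms: benzyl bromide, BrCc1ccccc1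
Why: Williamson ether synthesis on the phenoxide; the benzyl ether should survive every later organometallic, basic and oxidative step and is the one group that hydrogenolysis removes while silyl ethers stay.

Step 2
Reactants: 2 5-allyl-2-(benzyloxy)-1,3-dimethoxybenzene
Product: 4 3-[4-(benzyloxy)-3,5-dimethoxyphenyl]propan-1-ol, via B-alkyl-9-borabicyclononane 3 (not isolated)
Conditions: 9-BBN, THF, 0 → 25 °C; then NaOH, H2O2, H2O, 0 → 25 °C
Reagents that add atoms: hydrogen peroxide, OO
Why: Hydroboration–oxidation; the bulky borane adds boron to the terminal carbon and oxidative C–B cleavage gives the primary alcohol.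

Step 3
Reactants: 4 3-[4-(benzyloxy)-3,5-dimethoxyphenyl]propan-1-ol
Product: 5 3-[4-(benzyloxy)-2-bromo-3,5-dimethoxyphenyl]propan-1-ol
Conditions: NBS (1.0 equiv), MeCN, 0 °C
Reagents that add atoms: N-bromosuccinimide, O=C1CCC(=O)N1Br
Why: Electrophilic aromatic bromination; the two free ring positions are equivalent and each is ortho and para to a methoxy group, so one equivalent should give the monobromide next to the side chain while the unactivated benzyl ring stays untouched.

Step 4
Reactants: 5 3-[4-(benzyloxy)-2-bromo-3,5-dimethoxyphenyl]propan-1-ol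
Product: 6 {3-[4-(benzyloxy)-2-bromo-3,5-dimethoxyphenyl]propoxy}(tert-butyl)dimethylsilane
Conditions: t-BuMe2SiCl, imidazole, DMF, 25 °C
Reagents that add atoms: tert-butyldimethylsilyl chloride, CC(C)(C)[Si](C)(C)Cl
Why: Silylation of the primary alcohol; the arm must be masked at the alcohol level because an ortho-metallated propanoate would cyclise to an indanone in step 9.

Step 5
Reactants: 7 4-hydroxy-3,5-dimethoxybenzaldehyde (syringaldehyde)
Product: 8 4-[(tert-butyldimethylsilyl)oxy]-3,5-dimethoxybenzaldehyde
Conditions: t-BuMe2SiCl, imidazole, DMF, 25 °C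
Reagents that add atoms: tert-butyldimethylsilyl chloride, CC(C)(C)[Si](C)(C)Cl
Why: Silylation of the phenol; the aryl silyl ether should tolerate hydride, organomagnesium and amide bases at low temperature and mild acid, and leaves with fluoride at the end.

Step 6
Reactants: 8 4-[(tert-butyldimethylsilyl)oxy]-3,5-dimethoxybenzaldehyde; 9 triethyl phosphonoacetate
Product: 10 ethyl (E)-3-ArSi-prop-2-enoate
Conditions: NaH, THF, 0 → 25 °C
Reagents that add atoms: none
Why: Horner–Wadsworth–Emmons olefination; the stabilised phosphonate anion gives the E cinnamate under thermodynamic control of the elimination.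

Step 7
Reactants: 10 ethyl (E)-3-ArSi-prop-2-enoate
Product: 11 (E)-3-ArSi-prop-2-en-1-ol
Conditions: i-Bu2AlH (2.2 equiv), CH2Cl2, −78 °C; aqueous KNaC4H4O6 (tartrate)
Reagents that add atoms: none
Why: 1,2-Reduction of the conjugated ester to the allylic alcohol by the aluminium hydride at low temperature, with no conjugate reduction.

Step 8
Reactants: 11 (E)-3-ArSi-prop-2-en-1-ol
Product: 13 tert-butyl{4-[(E)-3-chloroprop-1-en-1-yl]-2,6-dimethoxyphenoxy}dimethylsilane, via allylic methanesulfonate 12 (not isolated)
Conditions: MeSO2Cl, 2,4,6-collidine, LiCl, DMF, 0 °C; used crude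
Reagents that add atoms: lithium chloride, [Li+].[Cl-]; methanesulfonyl chloride, CS(=O)(=O)Cl (its chloride joins the same pool)
Why: Sulfonylation and in situ chloride displacement; conjugation with the arene keeps the chloride primary and E, and the labile electron-rich allylic chloride is carried on without storage.

Step 9
Reactants: 6 {3-[4-(benzyloxy)-2-bromo-3,5-dimethoxyphenyl]propoxy}(tert-butyl)dimethylsilane; 13 tert-butyl{4-[(E)-3-chloroprop-1-en-1-yl]-2,6-dimethoxyphenoxy}dimethylsilane
Product: 15 {3-[4-(benzyloxy)-2-[(1S)-1-ArSi-prop-2-en-1-yl]-3,5-dimethoxyphenyl]propoxy}(tert-butyl)dimethylsilane, via arylmagnesium bromide 14 (not isolated)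
Conditions: 6, Mg (I2-activated), Et2O–THF, 35 °C; then added over 2 h to 13, CuBr·SMe2 (5 mol %), binaphthol N,N-bis(1-phenylethyl)phosphoramidite (6 mol %; axis and both centres of like configuration, whichever enantiomer leads to the 1S product), CH2Cl2, −78 °C
Reagents that add atoms: none
Why: Copper-catalysed enantioselective allylic arylation (SN2′): the arylcopper species from 14 adds at the γ-carbon anti to chloride, the σ-allyl trivalent copper intermediate reductively eliminates to the branched product, and the chiral phosphoramidite on copper selects the alkene face to set C1 (S); slow addition at −78 °C should hold back the uncatalysed linear pathway.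

Step 10
Reactants: 15 {3-[4-(benzyloxy)-2-[(1S)-1-ArSi-prop-2-en-1-yl]-3,5-dimethoxyphenyl]propoxy}(tert-butyl)dimethylsilane
Product: 16 3-[4-(benzyloxy)-2-[(1S)-1-ArSi-prop-2-en-1-yl]-3,5-dimethoxyphenyl]propan-1-ol
Conditions: camphorsulfonic acid (10 mol %), MeOH–CH2Cl2, 0 °C
Reagents that add atoms: none
Why: Acid-catalysed methanolysis of the primary alkyl silyl ether; the hindered aryl silyl ether is far slower to cleave under acid and should remain.

Step 11
Reactants: 16 3-[4-(benzyloxy)-2-[(1S)-1-ArSi-prop-2-en-1-yl]-3,5-dimethoxyphenyl]propan-1-ol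
Product: 18 3-[4-(benzyloxy)-2-[(1S)-1-ArSi-prop-2-en-1-yl]-3,5-dimethoxyphenyl]propanoic acid, via aldehyde 17 (not isolated)
Conditions: TEMPO (20 mol %), PhI(OAc)2 (2.2 equiv), MeCN–H2O (1:1), 25 °C
Reagents that add atoms: water, O
Why: Oxoammonium-mediated oxidation of the primary alcohol to the aldehyde and, through its hydrate, to the acid; the terminal alkene, the aryl ethers and the C1–H should not react under these conditions.

Step 12
Reactants: 18 3-[4-(benzyloxy)-2-[(1S)-1-ArSi-prop-2-en-1-yl]-3,5-dimethoxyphenyl]propanoic acid; 19 allyl alcohol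
Product: 20 prop-2-en-1-yl 3-[4-(benzyloxy)-2-[(1S)-1-ArSi-prop-2-en-1-yl]-3,5-dimethoxyphenyl]propanoate
Conditions: DCC, DMAP (cat.), CH2Cl2, 0 → 25 °C
Reagents that add atoms: none
Why: Steglich esterification through the O-acylisourea and acylpyridinium; neutral conditions leave the silyl ether and C1 untouched.

Step 13
Reactants: 20 prop-2-en-1-yl 3-[4-(benzyloxy)-2-[(1S)-1-ArSi-prop-2-en-1-yl]-3,5-dimethoxyphenyl]propanoate
Product: 21 (6Z,8S)-8-ArSi-10-(benzyloxy)-9,11-dimethoxy-1,2,5,8-tetrahydro-3H-4-benzoxecin-3-one (ten-membered lactone; ring position 8 is C1)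
Conditions: second-generation Grubbs catalyst (5–10 mol %), 1,4-benzoquinone (10 mol %), CH2Cl2 (0.001 M), 40 °C
Reagents that add atoms: none
Why: Ring-closing metathesis with loss of ethene; the carbene should load on the unhindered allyl ester and close onto the hindered vinyl group, a ten-membered ring already holding the arene and the ester can take only the Z alkene, and benzoquinone suppresses hydride-mediated alkene migration towards C1.

Step 14
Reactants: 21 (6Z,8S)-8-ArSi-10-(benzyloxy)-9,11-dimethoxy-1,2,5,8-tetrahydro-3H-4-benzoxecin-3-one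
Product: 24 (1S,2R,3S)-1-ArSi-7-(benzyloxy)-6,8-dimethoxy-2-vinyl-1,2,3,4-tetrahydronaphthalene-3-carboxylic acid, via silyl ketene acetal 22 (not isolated), via trimethylsilyl ester 23 (not isolated)
Conditions: LiN(iPr)2 (1.5 equiv), Me3SiCl–Et3N (premixed), THF, −100 → −78 °C; then 25 → 65 °C; 1 M HCl, THF–H2O, 25 °C
Reagents that add atoms: none
Why: This is an Ireland–Claisen rearrangement run as a ring contraction: the amide base removes a C3–H (carbonyl-activated and far less shielded than the diaryl-allylic C1–H) and the chlorosilane already present traps the enolate as 22 before it can attack a second lactone. On warming, 22 should undergo a concerted suprafacial [3,3] shift in which C3 bonds to C2 as the allylic C–O bond breaks, so the ten-membered ring is exchanged for six-membered ring B (in effect a 6-exo closure onto the alkene carbon, delivered through the sigmatropic array) with a silyl carboxylate on C3 and a vinyl group on C2; aqueous acid then hydrolyses 23 to 24. The closest known reaction type is the ester-enolate Claisen contraction of unsaturated macrolactones to 2-vinylcycloalkanecarboxylic acids. Both ends of the four-atom tether (C4 on the ketene acetal, C1 on the Z alkene) occupy inward positions of the six-atom array, so only a boat-shaped transition state is within reach, and this places carboxyl and vinyl cis at C3, a centre removed in step 19. The C2 configuration is controlled by C1: allylic 1,3-strain in the Z alkene holds C1–H in the alkene plane, ring A and ArSi then lie on opposite faces, and the tether can bring C3 only to the face carrying ring A, so the vinyl group ends trans to the aryl group (2R from 1S). The step needs site-selective enolisation, secured by the internal silyl quench at low temperature and the shielding of C1–H, and diastereofacial selectivity, secured by the single C1 centre together with the Z geometry.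

Step 15
Reactants: 24 (1S,2R,3S)-1-ArSi-7-(benzyloxy)-6,8-dimethoxy-2-vinyl-1,2,3,4-tetrahydronaphthalene-3-carboxylic acid
Product: 25 methyl (1S,2R,3S)-1-ArSi-7-(benzyloxy)-6,8-dimethoxy-2-vinyl-1,2,3,4-tetrahydronaphthalene-3-carboxylate
Conditions: Me3SiCHN2, PhMe–MeOH (4:1), 0 °C
Reagents that add atoms: (trimethylsilyl)diazomethane, C[Si](C)(C)C=[N+]=[N-]
Why: O-Methylation of the acid by the diazoalkane (protonation, then displacement of N2, with methanol removing silicon); no base is present, so no centre can epimerise.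

Step 16
Reactants: 25 methyl (1S,2R,3S)-1-ArSi-7-(benzyloxy)-6,8-dimethoxy-2-vinyl-1,2,3,4-tetrahydronaphthalene-3-carboxylate
Product: 27 methyl (1S,2R,3S)-1-ArSi-7-(benzyloxy)-2-formyl-6,8-dimethoxy-1,2,3,4-tetrahydronaphthalene-3-carboxylate, via vicinal diol 26 (not isolated)
Conditions: OsO4 (2 mol %), NaIO4 (4 equiv), 2,6-lutidine, dioxane–H2O (3:1), 25 °C
Reagents that add atoms: osmium tetroxide, O=[Os](=O)(=O)=O; sodium periodate, [Na+].[O-]I(=O)(=O)=O; water, O (together they supply and renew the oxygen that ends on C9)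
Why: Lemieux–Johnson cleavage: dihydroxylation of the only alkene, then periodate scission of the diol; both phenols are protected, so periodate has no phenol to oxidise, and the buffered medium should leave the C2 centre alone.

Step 17
Reactants: 27 methyl (1S,2R,3S)-1-ArSi-7-(benzyloxy)-2-formyl-6,8-dimethoxy-1,2,3,4-tetrahydronaphthalene-3-carboxylate
Product: 28 methyl (1S,2R,3S)-1-ArSi-7-(benzyloxy)-6,8-dimethoxy-2-{[(triethylsilyl)oxy]methyl}-1,2,3,4-tetrahydronaphthalene-3-carboxylate
Conditions: Et3SiH (1.5 equiv), RhCl(PPh3)3 (1 mol %), PhMe, 50 °C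
Reagents that add atoms: triethylsilane, CC[SiH](CC)CC
Why: Rhodium-catalysed hydrosilylation of the aldehyde gives the silyl ether directly, so no free alkoxide or alcohol ever sits cis to the C3 ester, where it would close to the γ-lactone; esters are not reduced under these conditions.

Step 18
Reactants: 28 methyl (1S,2R,3S)-1-ArSi-7-(benzyloxy)-6,8-dimethoxy-2-{[(triethylsilyl)oxy]methyl}-1,2,3,4-tetrahydronaphthalene-3-carboxylate
Product: 29 methyl (1S,2R,3S)-1-ArSi-7-hydroxy-6,8-dimethoxy-2-{[(triethylsilyl)oxy]methyl}-1,2,3,4-tetrahydronaphthalene-3-carboxylate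
Conditions: H2 (1 atm), 10% Pd/C, EtOAc, 25 °C
Reagents that add atoms: none
Why: Hydrogenolysis of the aryl benzyl ether; no alkene remains at this stage, and both silyl ethers and the ester should be inert in ethyl acetate.

Step 19
Reactants: 29 methyl (1S,2R,3S)-1-ArSi-7-hydroxy-6,8-dimethoxy-2-{[(triethylsilyl)oxy]methyl}-1,2,3,4-tetrahydronaphthalene-3-carboxylate
Product: 31 methyl (1S,2R)-1-ArSi-7-hydroxy-6,8-dimethoxy-2-{[(triethylsilyl)oxy]methyl}-1,2-dihydronaphthalene-3-carboxylate, via quinone methide 30 (not isolated)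
Conditions: Ag2O (3 equiv), CH2Cl2, 25 °C, dark; filter; then Et3N (1 equiv), CH2Cl2, 0 → 25 °C
Reagents that add atoms: none
Why: Two-electron oxidation of the 4-alkyl-2,6-dimethoxyphenol gives the para-quinone methide at C4, and the amine then removes C3–H (α to the ester and vinylogous to the methide), so rearomatisation leaves the C3=C4 enoate (quinone methide tautomerisation); the silyl ether keeps the Ar′ ring from oxidising, and C1 and C2 are not involved.

Step 20
Reactants: 31 methyl (1S,2R)-1-ArSi-7-hydroxy-6,8-dimethoxy-2-{[(triethylsilyl)oxy]methyl}-1,2-dihydronaphthalene-3-carboxylate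
Product: 32 methyl (1S,2R)-7-hydroxy-1-(4-hydroxy-3,5-dimethoxyphenyl)-2-(hydroxymethyl)-6,8-dimethoxy-1,2-dihydronaphthalene-3-carboxylate
Conditions: Bu4NF, AcOH (1:1, 3 equiv), THF, 0 → 25 °C
Reagents that add atoms: none
Why: Fluoride cleaves the aryl and the alkyl Si–O bonds in one operation; acetic acid buffers the phenoxide and alkoxide so that neither lactonisation nor double-bond migration from C3=C4 should set in.

## Compound list

1 | 4-allyl-2,6-dimethoxyphenol | C=CCc1cc(OC)c(O)c(OC)c1 | starting material
2 | 5-allyl-2-(benzyloxy)-1,3-dimethoxybenzene | C=CCc1cc(OC)c(OCc2ccccc2)c(OC)c1 | intermediate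
3 | 9-{3-[4-(benzyloxy)-3,5-dimethoxyphenyl]propyl}-9-borabicyclo[3.3.1]nonane | COc1cc(CCCB2C3CCCC2CCC3)cc(OC)c1OCc1ccccc1 | intermediate
4 | 3-[4-(benzyloxy)-3,5-dimethoxyphenyl]propan-1-ol | OCCCc1cc(OC)c(OCc2ccccc2)c(OC)c1 | intermediate
5 | 3-[4-(benzyloxy)-2-bromo-3,5-dimethoxyphenyl]propan-1-ol | OCCCc1cc(OC)c(OCc2ccccc2)c(OC)c1Br | intermediate
6 | {3-[4-(benzyloxy)-2-bromo-3,5-dimethoxyphenyl]propoxy}(tert-butyl)dimethylsilane | CC(C)(C)[Si](C)(C)OCCCc1cc(OC)c(OCc2ccccc2)c(OC)c1Br | intermediate
7 | 4-hydroxy-3,5-dimethoxybenzaldehyde (syringaldehyde) | COc1cc(C=O)cc(OC)c1O | starting material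
8 | 4-[(tert-butyldimethylsilyl)oxy]-3,5-dimethoxybenzaldehyde | COc1cc(C=O)cc(OC)c1O[Si](C)(C)C(C)(C)C | intermediate
9 | triethyl phosphonoacetate | CCOC(=O)CP(=O)(OCC)OCC | starting material
10 | ethyl (E)-3-{4-[(tert-butyldimethylsilyl)oxy]-3,5-dimethoxyphenyl}prop-2-enoate | CCOC(=O)/C=C/c1cc(OC)c(O[Si](C)(C)C(C)(C)C)c(OC)c1 | intermediate
11 | (E)-3-{4-[(tert-butyldimethylsilyl)oxy]-3,5-dimethoxyphenyl}prop-2-en-1-ol | OC/C=C/c1cc(OC)c(O[Si](C)(C)C(C)(C)C)c(OC)c1 | intermediate
12 | (E)-3-{4-[(tert-butyldimethylsilyl)oxy]-3,5-dimethoxyphenyl}prop-2-en-1-yl methanesulfonate | CS(=O)(=O)OC/C=C/c1cc(OC)c(O[Si](C)(C)C(C)(C)C)c(OC)c1 | intermediate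
13 | tert-butyl{4-[(E)-3-chloroprop-1-en-1-yl]-2,6-dimethoxyphenoxy}dimethylsilane | ClC/C=C/c1cc(OC)c(O[Si](C)(C)C(C)(C)C)c(OC)c1 | intermediate
14 | {3-(benzyloxy)-6-[3-(tert-butyldimethylsilyloxy)propyl]-2,4-dimethoxyphenyl}magnesium bromide | CC(C)(C)[Si](C)(C)OCCCc1cc(OC)c(OCc2ccccc2)c(OC)c1[Mg]Br | intermediate
15 | {3-[4-(benzyloxy)-2-[(1S)-1-{4-[(tert-butyldimethylsilyl)oxy]-3,5-dimethoxyphenyl}prop-2-en-1-yl]-3,5-dimethoxyphenyl]propoxy}(tert-butyl)dimethylsilane | CC(C)(C)[Si](C)(C)OCCCc1cc(OC)c(OCc2ccccc2)c(OC)c1[C@H](c1cc(OC)c(O[Si](C)(C)C(C)(C)C)c(OC)c1)C=C | intermediate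
16 | 3-[4-(benzyloxy)-2-[(1S)-1-{4-[(tert-butyldimethylsilyl)oxy]-3,5-dimethoxyphenyl}prop-2-en-1-yl]-3,5-dimethoxyphenyl]propan-1-ol | OCCCc1cc(OC)c(OCc2ccccc2)c(OC)c1[C@H](c1cc(OC)c(O[Si](C)(C)C(C)(C)C)c(OC)c1)C=C | intermediate
17 | 3-[4-(benzyloxy)-2-[(1S)-1-{4-[(tert-butyldimethylsilyl)oxy]-3,5-dimethoxyphenyl}prop-2-en-1-yl]-3,5-dimethoxyphenyl]propanal | O=CCCc1cc(OC)c(OCc2ccccc2)c(OC)c1[C@H](c1cc(OC)c(O[Si](C)(C)C(C)(C)C)c(OC)c1)C=C | intermediate
18 | 3-[4-(benzyloxy)-2-[(1S)-1-{4-[(tert-butyldimethylsilyl)oxy]-3,5-dimethoxyphenyl}prop-2-en-1-yl]-3,5-dimethoxyphenyl]propanoic acid | OC(=O)CCc1cc(OC)c(OCc2ccccc2)c(OC)c1[C@H](c1cc(OC)c(O[Si](C)(C)C(C)(C)C)c(OC)c1)C=C | intermediate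
19 | allyl alcohol (prop-2-en-1-ol) | C=CCO | starting material
20 | prop-2-en-1-yl 3-[4-(benzyloxy)-2-[(1S)-1-{4-[(tert-butyldimethylsilyl)oxy]-3,5-dimethoxyphenyl}prop-2-en-1-yl]-3,5-dimethoxyphenyl]propanoate | C=CCOC(=O)CCc1cc(OC)c(OCc2ccccc2)c(OC)c1[C@H](c1cc(OC)c(O[Si](C)(C)C(C)(C)C)c(OC)c1)C=C | intermediate
21 | (6Z,8S)-10-(benzyloxy)-8-{4-[(tert-butyldimethylsilyl)oxy]-3,5-dimethoxyphenyl}-9,11-dimethoxy-1,2,5,8-tetrahydro-3H-4-benzoxecin-3-one | O=C1CCc2cc(OC)c(OCc3ccccc3)c(OC)c2[C@H](c2cc(OC)c(O[Si](C)(C)C(C)(C)C)c(OC)c2)/C=C\CO1 | intermediate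
22 | O-trimethylsilyl ketene acetal of 21 (ring C=C between C3 and the acetal carbon, ring oxygen cis to C4; S at C1, Z alkene) | C[Si](C)(C)O/C1=C/Cc2cc(OC)c(OCc3ccccc3)c(OC)c2[C@H](c2cc(OC)c(O[Si](C)(C)C(C)(C)C)c(OC)c2)/C=C\CO1 | intermediate
23 | trimethylsilyl (1S,2R,3S)-7-(benzyloxy)-1-{4-[(tert-butyldimethylsilyl)oxy]-3,5-dimethoxyphenyl}-6,8-dimethoxy-2-vinyl-1,2,3,4-tetrahydronaphthalene-3-carboxylate | C[Si](C)(C)OC(=O)[C@H]1Cc2cc(OC)c(OCc3ccccc3)c(OC)c2[C@H](c2cc(OC)c(O[Si](C)(C)C(C)(C)C)c(OC)c2)[C@H]1C=C | intermediate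
24 | (1S,2R,3S)-7-(benzyloxy)-1-{4-[(tert-butyldimethylsilyl)oxy]-3,5-dimethoxyphenyl}-6,8-dimethoxy-2-vinyl-1,2,3,4-tetrahydronaphthalene-3-carboxylic acid (aryl and vinyl trans, vinyl and carboxyl cis) | OC(=O)[C@H]1Cc2cc(OC)c(OCc3ccccc3)c(OC)c2[C@H](c2cc(OC)c(O[Si](C)(C)C(C)(C)C)c(OC)c2)[C@H]1C=C | intermediate
25 | methyl (1S,2R,3S)-7-(benzyloxy)-1-{4-[(tert-butyldimethylsilyl)oxy]-3,5-dimethoxyphenyl}-6,8-dimethoxy-2-vinyl-1,2,3,4-tetrahydronaphthalene-3-carboxylate | COC(=O)[C@H]1Cc2cc(OC)c(OCc3ccccc3)c(OC)c2[C@H](c2cc(OC)c(O[Si](C)(C)C(C)(C)C)c(OC)c2)[C@H]1C=C | intermediate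
26 | methyl (1S,2R,3S)-7-(benzyloxy)-1-{4-[(tert-butyldimethylsilyl)oxy]-3,5-dimethoxyphenyl}-2-(1,2-dihydroxyethyl)-6,8-dimethoxy-1,2,3,4-tetrahydronaphthalene-3-carboxylate (both carbinol epimers) | COC(=O)[C@H]1Cc2cc(OC)c(OCc3ccccc3)c(OC)c2[C@H](c2cc(OC)c(O[Si](C)(C)C(C)(C)C)c(OC)c2)[C@H]1C(O)CO | intermediate
27 | methyl (1S,2R,3S)-7-(benzyloxy)-1-{4-[(tert-butyldimethylsilyl)oxy]-3,5-dimethoxyphenyl}-2-formyl-6,8-dimethoxy-1,2,3,4-tetrahydronaphthalene-3-carboxylate | COC(=O)[C@H]1Cc2cc(OC)c(OCc3ccccc3)c(OC)c2[C@H](c2cc(OC)c(O[Si](C)(C)C(C)(C)C)c(OC)c2)[C@H]1C=O | intermediate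
28 | methyl (1S,2R,3S)-7-(benzyloxy)-1-{4-[(tert-butyldimethylsilyl)oxy]-3,5-dimethoxyphenyl}-6,8-dimethoxy-2-{[(triethylsilyl)oxy]methyl}-1,2,3,4-tetrahydronaphthalene-3-carboxylate | COC(=O)[C@H]1Cc2cc(OC)c(OCc3ccccc3)c(OC)c2[C@H](c2cc(OC)c(O[Si](C)(C)C(C)(C)C)c(OC)c2)[C@H]1CO[Si](CC)(CC)CC | intermediate
29 | methyl (1S,2R,3S)-1-{4-[(tert-butyldimethylsilyl)oxy]-3,5-dimethoxyphenyl}-7-hydroxy-6,8-dimethoxy-2-{[(triethylsilyl)oxy]methyl}-1,2,3,4-tetrahydronaphthalene-3-carboxylate | COC(=O)[C@H]1Cc2cc(OC)c(O)c(OC)c2[C@H](c2cc(OC)c(O[Si](C)(C)C(C)(C)C)c(OC)c2)[C@H]1CO[Si](CC)(CC)CC | intermediate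
30 | ring A para-quinone methide of 29 (C7 carbonyl, C4=C4a double bond; 1S,2R,3S) | COC(=O)[C@H]1C=C2C=C(OC)C(=O)C(OC)=C2[C@H](c2cc(OC)c(O[Si](C)(C)C(C)(C)C)c(OC)c2)[C@H]1CO[Si](CC)(CC)CC | intermediate
31 | methyl (1S,2R)-1-{4-[(tert-butyldimethylsilyl)oxy]-3,5-dimethoxyphenyl}-7-hydroxy-6,8-dimethoxy-2-{[(triethylsilyl)oxy]methyl}-1,2-dihydronaphthalene-3-carboxylate | COC(=O)C1=Cc2cc(OC)c(O)c(OC)c2[C@H](c2cc(OC)c(O[Si](C)(C)C(C)(C)C)c(OC)c2)[C@H]1CO[Si](CC)(CC)CC | intermediate
32 | methyl (1S,2R)-7-hydroxy-1-(4-hydroxy-3,5-dimethoxyphenyl)-2-(hydroxymethyl)-6,8-dimethoxy-1,2-dihydronaphthalene-3-carboxylate | COC(=O)C1=Cc2cc(OC)c(O)c(OC)c2[C@H](c2cc(OC)c(O)c(OC)c2)[C@H]1CO | target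

## Step count and least certain steps

Total step count: 20. Longest linear sequence: 16 steps (steps 1–4 and 9–20; the branch through steps 5–8 is equally long).

**Step 9 (enantioselective arylation).** The likeliest failure is loss of γ-selectivity: reductive elimination of the di-ortho-substituted aryl group may be slow enough for the allylcopper intermediate to equilibrate to the linear, achiral product. A second risk is erosion of enantioselectivity by the uncatalysed background reaction of the organomagnesium reagent. The fallback changes the metal and the mechanism to an iridium allyl pathway, whose preference for the branched product does not depend on fast reductive elimination. It sets out from 11 and 14: methyl chloroformate and pyridine would convert 11 into the allylic methyl carbonate F1, and ZnBr2 would convert 14 into the arylzinc bromide F2. Coupling of F1 and F2 with [Ir(cod)Cl]2, (S,S,S)-binaphthol N,N-bis(1-phenylethyl)phosphoramidite and LiBr in THF would return to the route at 15.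

**Step 13 (ring-closing metathesis).** The likeliest failure is oligomerisation or cyclic dimer formation, because metathesis is reversible and the strained ten-membered ring may lose out thermodynamically; alkene migration towards C1 is a second risk. The fallback builds the Z alkene first and closes the ring irreversibly at the ester bond. It sets out from 18: Z-selective cross-metathesis with (Z)-but-2-ene-1,4-diol, using the dithiolate complex Ru(=CH-C6H4-2-O-i-Pr)(SIMes)(S2C6H2Cl2), would give the (Z)-hydroxy acid F3. Mixed-anhydride macrolactonisation of F3 with 2-methyl-6-nitrobenzoic anhydride and DMAP under high dilution would return to the route at 21.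

**Step 14 (key step).** Three things could go wrong: competing deprotonation at C1, leading to racemisation or alkene migration; self-condensation of the lactone enolate before silylation; or a boat transition state so strained that the ketene acetal decomposes on heating before it rearranges. The fallback replaces the sigmatropic shift by an ionic SN2′ ring closure that forms the same C2–C3 bond under the same allylic-strain control from C1. It sets out from 21: neutral methanolysis (Bu2SnO, MeOH, 65 °C) would give the (Z)-hydroxy methyl ester F4, and CBr4 with PPh3 the allylic bromide F5. KN(SiMe3)2 in THF at −78 °C would then close ring B by intramolecular ester-enolate SN2′ alkylation. If carboxyl and vinyl end up cis, the product is 25 itself. If they end up trans, it is the C3 epimer F6, and because C3 is erased later F6 is simply taken through the operations of steps 16 to 19: the diol F7 (not isolated), the aldehyde F8, the triethylsilyl ether F9, the phenol F10 and the quinone methide F11 (not isolated). Either way the fallback returns to the route at 31 at the latest.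

**Step 19 (oxidation and tautomerisation).** The quinone methide may be trapped intermolecularly (by water or by dimerisation), the phenol may be over-oxidised, or excess base may move the new double bond on to C2=C3. The fallback introduces C3=C4 by selenoxide elimination, without any quinone methide. It sets out from 28: LiN(iPr)2 then PhSeBr in THF at −78 °C would give the α-phenylselanyl ester F12, and H2O2 with pyridine would cause syn elimination towards the benzylic C4 to give the benzyl-protected enoate F13. BCl3 with pentamethylbenzene in CH2Cl2 at −78 °C would then remove the benzyl group without touching the alkene and return to the route at 31.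

## Further compounds

F1 | step 9 | (E)-3-{4-[(tert-butyldimethylsilyl)oxy]-3,5-dimethoxyphenyl}prop-2-en-1-yl methyl carbonate | COC(=O)OC/C=C/c1cc(OC)c(O[Si](C)(C)C(C)(C)C)c(OC)c1
F2 | step 9 | {3-(benzyloxy)-6-[3-(tert-butyldimethylsilyloxy)propyl]-2,4-dimethoxyphenyl}zinc bromide | CC(C)(C)[Si](C)(C)OCCCc1cc(OC)c(OCc2ccccc2)c(OC)c1[Zn]Br
F3 | step 13 | 3-[4-(benzyloxy)-2-[(1S,2Z)-1-{4-[(tert-butyldimethylsilyl)oxy]-3,5-dimethoxyphenyl}-4-hydroxybut-2-en-1-yl]-3,5-dimethoxyphenyl]propanoic acid | OC(=O)CCc1cc(OC)c(OCc2ccccc2)c(OC)c1[C@H](c1cc(OC)c(O[Si](C)(C)C(C)(C)C)c(OC)c1)/C=C\CO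
F4 | step 14 | methyl 3-[4-(benzyloxy)-2-[(1S,2Z)-1-{4-[(tert-butyldimethylsilyl)oxy]-3,5-dimethoxyphenyl}-4-hydroxybut-2-en-1-yl]-3,5-dimethoxyphenyl]propanoate | COC(=O)CCc1cc(OC)c(OCc2ccccc2)c(OC)c1[C@H](c1cc(OC)c(O[Si](C)(C)C(C)(C)C)c(OC)c1)/C=C\CO
F5 | step 14 | methyl 3-[4-(benzyloxy)-2-[(1S,2Z)-4-bromo-1-{4-[(tert-butyldimethylsilyl)oxy]-3,5-dimethoxyphenyl}but-2-en-1-yl]-3,5-dimethoxyphenyl]propanoate | COC(=O)CCc1cc(OC)c(OCc2ccccc2)c(OC)c1[C@H](c1cc(OC)c(O[Si](C)(C)C(C)(C)C)c(OC)c1)/C=C\CBr
F6 | step 14 | methyl (1S,2R,3R)-7-(benzyloxy)-1-{4-[(tert-butyldimethylsilyl)oxy]-3,5-dimethoxyphenyl}-6,8-dimethoxy-2-vinyl-1,2,3,4-tetrahydronaphthalene-3-carboxylate (C3 epimer of 25) | COC(=O)[C@@H]1Cc2cc(OC)c(OCc3ccccc3)c(OC)c2[C@H](c2cc(OC)c(O[Si](C)(C)C(C)(C)C)c(OC)c2)[C@H]1C=C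
F7 | step 14 | C3 epimer of diol 26 (1S,2R,3R; both carbinol epimers) | COC(=O)[C@@H]1Cc2cc(OC)c(OCc3ccccc3)c(OC)c2[C@H](c2cc(OC)c(O[Si](C)(C)C(C)(C)C)c(OC)c2)[C@H]1C(O)CO
F8 | step 14 | methyl (1S,2R,3R)-7-(benzyloxy)-1-{4-[(tert-butyldimethylsilyl)oxy]-3,5-dimethoxyphenyl}-2-formyl-6,8-dimethoxy-1,2,3,4-tetrahydronaphthalene-3-carboxylate (C3 epimer of 27) | COC(=O)[C@@H]1Cc2cc(OC)c(OCc3ccccc3)c(OC)c2[C@H](c2cc(OC)c(O[Si](C)(C)C(C)(C)C)c(OC)c2)[C@H]1C=O
F9 | step 14 | methyl (1S,2R,3R)-7-(benzyloxy)-1-{4-[(tert-butyldimethylsilyl)oxy]-3,5-dimethoxyphenyl}-6,8-dimethoxy-2-{[(triethylsilyl)oxy]methyl}-1,2,3,4-tetrahydronaphthalene-3-carboxylate (C3 epimer of 28) | COC(=O)[C@@H]1Cc2cc(OC)c(OCc3ccccc3)c(OC)c2[C@H](c2cc(OC)c(O[Si](C)(C)C(C)(C)C)c(OC)c2)[C@H]1CO[Si](CC)(CC)CC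
F10 | step 14 | methyl (1S,2R,3R)-1-{4-[(tert-butyldimethylsilyl)oxy]-3,5-dimethoxyphenyl}-7-hydroxy-6,8-dimethoxy-2-{[(triethylsilyl)oxy]methyl}-1,2,3,4-tetrahydronaphthalene-3-carboxylate (C3 epimer of 29) | COC(=O)[C@@H]1Cc2cc(OC)c(O)c(OC)c2[C@H](c2cc(OC)c(O[Si](C)(C)C(C)(C)C)c(OC)c2)[C@H]1CO[Si](CC)(CC)CC
F11 | step 14 | ring A para-quinone methide of F10 (C3 epimer of 30) | COC(=O)[C@@H]1C=C2C=C(OC)C(=O)C(OC)=C2[C@H](c2cc(OC)c(O[Si](C)(C)C(C)(C)C)c(OC)c2)[C@H]1CO[Si](CC)(CC)CC
F12 | step 19 | methyl (1S,2S,3R)-7-(benzyloxy)-1-{4-[(tert-butyldimethylsilyl)oxy]-3,5-dimethoxyphenyl}-6,8-dimethoxy-3-(phenylselanyl)-2-{[(triethylsilyl)oxy]methyl}-1,2,3,4-tetrahydronaphthalene-3-carboxylate (selenium anti to the C2 substituent) | COC(=O)[C@@]1([Se]c3ccccc3)Cc2cc(OC)c(OCc3ccccc3)c(OC)c2[C@H](c2cc(OC)c(O[Si](C)(C)C(C)(C)C)c(OC)c2)[C@H]1CO[Si](CC)(CC)CC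
F13 | step 19 | methyl (1S,2R)-7-(benzyloxy)-1-{4-[(tert-butyldimethylsilyl)oxy]-3,5-dimethoxyphenyl}-6,8-dimethoxy-2-{[(triethylsilyl)oxy]methyl}-1,2-dihydronaphthalene-3-carboxylate | COC(=O)C1=Cc2cc(OC)c(OCc3ccccc3)c(OC)c2[C@H](c2cc(OC)c(O[Si](C)(C)C(C)(C)C)c(OC)c2)[C@H]1CO[Si](CC)(CC)CC
A1 | alternative 1 | methyl (E)-2-(2-oxoethyl)-3-{3,5-dimethoxy-4-(methoxymethoxy)-2-[(3,5-dimethoxy-4-oxocyclohexa-2,5-dien-1-ylidene)methyl]phenyl}prop-2-enoate | COC(=O)/C(CC=O)=C/c1cc(OC)c(OCOC)c(OC)c1C=C1C=C(OC)C(=O)C(OC)=C1
A2 | alternative 1 | methyl (1S,2R)-2-formyl-1-(4-hydroxy-3,5-dimethoxyphenyl)-6,8-dimethoxy-7-(methoxymethoxy)-1,2-dihydronaphthalene-3-carboxylate | COC(=O)C1=Cc2cc(OC)c(OCOC)c(OC)c2[C@H](c2cc(OC)c(O)c(OC)c2)[C@H]1C=O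
A3 | alternative 2 | 2-[3,5-dimethoxy-4-(methoxymethoxy)benzyl]-3,5-dimethoxy-4-(methoxymethoxy)benzaldehyde | O=Cc1cc(OC)c(OCOC)c(OC)c1Cc1cc(OC)c(OCOC)c(OC)c1
A4 | alternative 2 | methyl (E)-4-[(tert-butyldimethylsilyl)oxy]but-2-enoate | COC(=O)/C=C/CO[Si](C)(C)C(C)(C)C
A5 | alternative 2 | methyl (1S,2R,3S,4S)-2-{[(tert-butyldimethylsilyl)oxy]methyl}-1-[3,5-dimethoxy-4-(methoxymethoxy)phenyl]-4-hydroxy-6,8-dimethoxy-7-(methoxymethoxy)-1,2,3,4-tetrahydronaphthalene-3-carboxylate | COC(=O)[C@@H]1[C@H](O)c2cc(OC)c(OCOC)c(OC)c2[C@H](c2cc(OC)c(OCOC)c(OC)c2)[C@H]1CO[Si](C)(C)C(C)(C)C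
A6 | alternative 3 | methyl (3R,4S)-4-[6-bromo-2,4-dimethoxy-3-(methoxymethoxy)phenyl]-3-{[(tert-butyldimethylsilyl)oxy]methyl}-4-[3,5-dimethoxy-4-(methoxymethoxy)phenyl]-2-methylidenebutanoate | COC(=O)C(=C)[C@H](CO[Si](C)(C)C(C)(C)C)[C@@H](c1cc(OC)c(OCOC)c(OC)c1)c1c(OC)c(OCOC)c(OC)cc1Br
A7 | alternative 3 | methyl (1S,2R)-2-{[(tert-butyldimethylsilyl)oxy]methyl}-1-[3,5-dimethoxy-4-(methoxymethoxy)phenyl]-6,8-dimethoxy-7-(methoxymethoxy)-1,2-dihydronaphthalene-3-carboxylate | COC(=O)C1=Cc2cc(OC)c(OCOC)c(OC)c2[C@H](c2cc(OC)c(OCOC)c(OC)c2)[C@H]1CO[Si](C)(C)C(C)(C)C
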